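**Retrosynthetic overview**

1. The CH2–O ester bond between the two halves is cut first: a dihydroxy acid (acyl half) opens a spiro‑epoxide (lactone half) at its CH2 end. This one C–O bond formation also releases the tertiary alcohol.
2. Lactone half: the seven‑membered lactone comes from ring‑closing metathesis. The cis ester/vinyl pair comes from conjugate vinylation of an enoate and kinetic protonation. The epoxide is carried as a chlorohydrin silyl ether made by ClCH2Li addition to an α‑iodoenone.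
3. Acyl half: Ti‑catalysed hydromagnesiation–carboxylation of a propargylic alcohol, which is made by a new Cu‑catalysed anti‑SN2′ alkynylation of a vinyl epoxide.
4. Both halves come from (S)‑cryptone, made by an organocatalytic Michael/aldol sequence from 3‑methylbutanal and methyl vinyl ketone.
5. Ring order: cyclohexenone (both halves), then spiro‑epoxide, then seven‑membered lactone, then the ester link.

Assumption: the SMILES is taken as drawn, so isopropyl and alkenyl are cis on the cyclohexene of the acyl half and trans on the cyclohexane of the lactone half.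

**Step 1**
Reactants: 1 3-methylbutanal; 2 but-3-en-2-one
Product: 4 (4S)-4-(propan-2-yl)cyclohex-2-en-1-one, via (2S)-5-oxo-2-(propan-2-yl)hexanal 3 (not isolated)
Conditions: (S)-2-[diphenyl(trimethylsilyloxy)methyl]pyrrolidine (5 mol %), ethyl 3,4-dihydroxybenzoate (20 mol %), neat, 4 °C; then LiOH, iPrOH, 25 °C
Reagents that add atoms: none
Why: Enamine Michael addition in which the diphenyl(silyloxy)methyl group shields one face of the E‑enamine sets the S centre, and base‑mediated intramolecular aldol condensation (Robinson annulation) then closes the cyclohexenone without touching it.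

**Step 2**
Reactants: 4 (4S)-4-(propan-2-yl)cyclohex-2-en-1-one
Product: 5 (3R,6S)-6-(propan-2-yl)-1-oxaspiro[2.5]oct-4-ene
Conditions: Me3S+ I−, n-BuLi, THF, −10 to 0 °C
Reagents that add atoms: trimethylsulfonium iodide, C[S+](C)C.[I-]
Why: Corey–Chaykovsky epoxidation, in which the sulfonium ylide adds 1,2 to the enone by axial attack on the face cis to the pseudo‑equatorial isopropyl group, so the epoxide CH2 ends cis and the oxygen trans to isopropyl (major isomer, minor one removed after step 3).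

**Step 3**
Reactants: 5 (3R,6S)-6-(propan-2-yl)-1-oxaspiro[2.5]oct-4-ene; 6 trimethyl(prop-2-yn-1-yloxy)silane
Product: 8 3-[(1R,6S)-3-(hydroxymethyl)-6-(propan-2-yl)cyclohex-2-en-1-yl]prop-2-yn-1-ol, via trimethylsilyl ether 7 (not isolated)
Conditions: 6, iBu2AlH, Et3N (5 mol %), hexanes, 50 °C; then 5, CuCl(SIMes) (5 mol %; SIMes = 1,3-bis(2,4,6-trimethylphenyl)imidazolidin-2-ylidene), THF, −30 to 0 °C; then 1 M HCl, THF, 25 °C
Reagents that add atoms: none
Why: Proposed new method: copper‑catalysed anti‑SN2′ alkynylation of a vinyl epoxide by an alkynylaluminium reagent, in which the alane binds and activates the epoxide oxygen and passes the alkynyl group to the NHC–copper centre, copper attacks the alkene terminus anti to the breaking C–O bond (the face cis to isopropyl, since the oxygen is trans to it) and reductive elimination forms the C(sp3)–C(sp) bond and sets C1 as R while the epoxide CH2–O becomes the ring CH2OH; the closest known reactions are the NHC–copper‑catalysed SN2′ substitution of allylic phosphates with alkynylaluminium reagents and the anti‑SN2′ opening of vinyl epoxides by alkyl and alkenyl cuprates.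

**Step 4**
Reactants: 8 3-[(1R,6S)-3-(hydroxymethyl)-6-(propan-2-yl)cyclohex-2-en-1-yl]prop-2-yn-1-ol
Product: 10 (2E)-2-(hydroxymethyl)-3-[(1R,6S)-3-(hydroxymethyl)-6-(propan-2-yl)cyclohex-2-en-1-yl]prop-2-enoic acid, via alkenylmagnesium bromide 9 (not isolated)
Conditions: iBuMgBr (3.3 equiv), Cp2TiCl2 (10 mol %), Et2O, 25 °C; then CO2, −20 to 25 °C; then 1 M HCl
Reagents that add atoms: carbon dioxide, O=C=O
Why: Titanium‑catalysed hydromagnesiation of the propargylic alkoxide is a syn addition that puts magnesium on the carbon next to CH2O, so carboxylation with retention gives the acid with the ring cis to CH2OH and trans to CO2H (E).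

**Step 5**
Reactants: 4 (4S)-4-(propan-2-yl)cyclohex-2-en-1-one
Product: 11 (4S)-2-iodo-4-(propan-2-yl)cyclohex-2-en-1-one
Conditions: I2, pyridine, CH2Cl2, 0 to 25 °C
Reagents that add atoms: iodine, II
Why: α‑Iodination of the enone by reversible pyridine conjugate addition, iodination of the enolate and elimination (Johnson iodination), which leaves the C4 stereocentre untouched.

**Step 6**
Reactants: 11 (4S)-2-iodo-4-(propan-2-yl)cyclohex-2-en-1-one
Product: 13 {[(1S,4S)-1-(chloromethyl)-2-iodo-4-(propan-2-yl)cyclohex-2-en-1-yl]oxy}(triethyl)silane, via lithium alkoxide 12 (not isolated)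
Conditions: ICH2Cl, MeLi·LiBr, THF, −78 °C; then Et3SiOTf, −78 to −40 °C
Reagents that add atoms: chloroiodomethane, ClCI; triethylsilyl trifluoromethanesulfonate, CC[Si](CC)(CC)OS(=O)(=O)C(F)(F)F
Why: Chloromethyllithium made in situ adds 1,2 to the ketone by the same axial attack as in step 2 (CH2Cl cis, oxygen trans to isopropyl), and silylation at −78 °C traps the chlorohydrin before it closes, giving a masked epoxide that survives the enolate chemistry ahead.

**Step 7**
Reactants: 13 {[(1S,4S)-1-(chloromethyl)-2-iodo-4-(propan-2-yl)cyclohex-2-en-1-yl]oxy}(triethyl)silane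
Product: 14 2-(trimethylsilyl)ethyl (3S,6R)-6-(chloromethyl)-3-(propan-2-yl)-6-[(triethylsilyl)oxy]cyclohex-1-ene-1-carboxylate
Conditions: Pd(PPh3)4 (5 mol %), CO (1 atm), Me3SiCH2CH2OH, Et3N, DMF, 60 °C
Reagents that add atoms: carbon monoxide, [C-]#[O+]; 2-(trimethylsilyl)ethanol, C[Si](C)(C)CCO
Why: Palladium‑catalysed alkoxycarbonylation of the alkenyl iodide (oxidative addition, CO insertion, alcoholysis) installs the carboxyl carbon, and the neighbouring silyl ether and chloride survive because β‑elimination from the alkenylpalladium would need a cyclic allene.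

**Step 8**
Reactants: 14 2-(trimethylsilyl)ethyl (3S,6R)-6-(chloromethyl)-3-(propan-2-yl)-6-[(triethylsilyl)oxy]cyclohex-1-ene-1-carboxylate
Product: 16 2-(trimethylsilyl)ethyl (1S,2S,3S,6R)-6-(chloromethyl)-2-ethenyl-3-(propan-2-yl)-6-[(triethylsilyl)oxy]cyclohexane-1-carboxylate, via silyl ketene acetal 15 (not isolated)
Conditions: CH2=CHMgBr, CuBr·SMe2 (20 mol %), Me3SiCl, THF, −78 to −50 °C; then AcOH, −78 to 0 °C
Reagents that add atoms: vinylmagnesium bromide, C=C[Mg]Br
Why: Copper‑catalysed, Me3SiCl‑accelerated conjugate addition delivers vinyl anti to the adjacent isopropyl group, and kinetic protonation of the silyl ketene acetal from the face opposite the vinyl and silyloxy groups gives the cis ester, while trapping as the ketene acetal avoids loss of the silyloxy group or cyclopropane formation with CH2Cl.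

**Step 9**
Reactants: 16 2-(trimethylsilyl)ethyl (1S,2S,3S,6R)-6-(chloromethyl)-2-ethenyl-3-(propan-2-yl)-6-[(triethylsilyl)oxy]cyclohexane-1-carboxylate; 17 tert-butyl 2-(bromomethyl)prop-2-enoate
Product: 19 2-(tert-butoxycarbonyl)prop-2-en-1-yl (3R,4S,5S,6S)-5-ethenyl-6-(propan-2-yl)-1-oxaspiro[2.5]octane-4-carboxylate, via tetrabutylammonium carboxylate 18 (not isolated)
Conditions: Bu4NF, THF, 0 to 25 °C; then 17, 25 °C
Reagents that add atoms: none
Why: Fluoride cleaves the 2-(trimethylsilyl)ethyl ester and the triethylsilyl ether, the tertiary alkoxide closes the epoxide by intramolecular Williamson displacement of chloride without touching the carbinol configuration, and the carboxylate is then O‑alkylated by the allylic bromide.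

**Step 10**
Reactants: 19 2-(tert-butoxycarbonyl)prop-2-en-1-yl (3R,4S,5S,6S)-5-ethenyl-6-(propan-2-yl)-1-oxaspiro[2.5]octane-4-carboxylate
Product: 20 tert-butyl (5aR,6S,9R,9aS)-1-oxo-6-(propan-2-yl)-3,5a,6,7,8,9a-hexahydro-1H-spiro[2-benzoxepine-9,2'-oxirane]-4-carboxylate
Conditions: RuCl2(SIMes)(=CH–C6H4-2-OiPr) (second-generation Hoveyda–Grubbs catalyst, 10 mol %), toluene (5 mM), 80 °C
Reagents that add atoms: none
Why: Ring‑closing metathesis between the vinyl group and the 1,1‑disubstituted acrylate closes the cis‑fused seven‑membered lactone, whose ring enforces the required alkene geometry (ring carbon cis to CH2O), and the epoxide and esters are inert to the ruthenium carbene.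

**Step 11**
Reactants: 20 tert-butyl (5aR,6S,9R,9aS)-1-oxo-6-(propan-2-yl)-3,5a,6,7,8,9a-hexahydro-1H-spiro[2-benzoxepine-9,2'-oxirane]-4-carboxylate; 10 (2E)-2-(hydroxymethyl)-3-[(1R,6S)-3-(hydroxymethyl)-6-(propan-2-yl)cyclohex-2-en-1-yl]prop-2-enoic acid
Product: 21 tert-butyl (5aR,6S,9R,9aS)-9-hydroxy-9-[({(2E)-2-(hydroxymethyl)-3-[(1R,6S)-3-(hydroxymethyl)-6-(propan-2-yl)cyclohex-2-en-1-yl]prop-2-enoyl}oxy)methyl]-1-oxo-6-(propan-2-yl)-1,3,5a,6,7,8,9,9a-octahydro-2-benzoxepine-4-carboxylate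
Conditions: Co(salen)(OTs) (5 mol %; trivalent cobalt, salen = (R,R)-N,N′-bis(3,5-di-tert-butylsalicylidene)cyclohexane-1,2-diamine dianion), iPr2NEt (0.3 equiv), tert-butyl methyl ether, 25 °C
Reagents that add atoms: none
Why: Key C–O bond formation by cobalt–salen‑catalysed ring opening of a 2,2‑disubstituted epoxide with a carboxylic acid, an SN2 attack at the CH2 terminus that forms the ester link and frees the tertiary alcohol with its configuration from step 6 retained, the free hydroxyls of 10 being far poorer nucleophiles than the cobalt‑bound carboxylate.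

**Step 12**
Reactants: 21 tert-butyl ester of the target
Product: 22 (5aR,6S,9R,9aS)-9-hydroxy-9-[({(2E)-2-(hydroxymethyl)-3-[(1R,6S)-3-(hydroxymethyl)-6-(propan-2-yl)cyclohex-2-en-1-yl]prop-2-enoyl}oxy)methyl]-1-oxo-6-(propan-2-yl)-1,3,5a,6,7,8,9,9a-octahydro-2-benzoxepine-4-carboxylic acid
Conditions: 85 % aq. H3PO4, toluene, 25 °C
Reagents that add atoms: none
Why: Acid‑mediated alkyl–oxygen (AAL1) cleavage of the tert‑butyl ester frees the conjugated acid under conditions mild enough to leave the lactone, the ester link and the three alcohols alone.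

**Compound list**

1 | 3-methylbutanal | CC(C)CC=O | starting material
2 | but-3-en-2-one | CC(=O)C=C | starting material
3 | (2S)-5-oxo-2-(propan-2-yl)hexanal | CC(C)[C@@H](C=O)CCC(C)=O | intermediate
4 | (4S)-4-(propan-2-yl)cyclohex-2-en-1-one, (S)-cryptone | CC(C)[C@@H]1CCC(=O)C=C1 | intermediate
5 | (3R,6S)-6-(propan-2-yl)-1-oxaspiro[2.5]oct-4-ene (O trans, CH2 cis to isopropyl) | CC(C)[C@@H]1CC[C@]2(CO2)C=C1 | intermediate
6 | trimethyl(prop-2-yn-1-yloxy)silane | C#CCO[Si](C)(C)C | starting material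
7 | trimethyl({3-[(1R,6S)-3-(hydroxymethyl)-6-(propan-2-yl)cyclohex-2-en-1-yl]prop-2-yn-1-yl}oxy)silane | C[Si](C)(C)OCC#C[C@H]1C=C(CO)CC[C@H]1C(C)C | intermediate
8 | 3-[(1R,6S)-3-(hydroxymethyl)-6-(propan-2-yl)cyclohex-2-en-1-yl]prop-2-yn-1-ol (alkynyl cis to isopropyl) | OCC#C[C@H]1C=C(CO)CC[C@H]1C(C)C | intermediate
9 | {(1E)-3-[(bromomagnesio)oxy]-1-[(1R,6S)-3-{[(bromomagnesio)oxy]methyl}-6-(propan-2-yl)cyclohex-2-en-1-yl]prop-1-en-2-yl}magnesium bromide | Br[Mg]/C(=C/[C@H]1C=C(CO[Mg]Br)CC[C@H]1C(C)C)CO[Mg]Br | intermediate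
10 | (2E)-2-(hydroxymethyl)-3-[(1R,6S)-3-(hydroxymethyl)-6-(propan-2-yl)cyclohex-2-en-1-yl]prop-2-enoic acid | O=C(O)/C(=C/[C@H]1C=C(CO)CC[C@H]1C(C)C)CO | intermediate
11 | (4S)-2-iodo-4-(propan-2-yl)cyclohex-2-en-1-one | CC(C)[C@@H]1CCC(=O)C(I)=C1 | intermediate
12 | lithium (1S,4S)-1-(chloromethyl)-2-iodo-4-(propan-2-yl)cyclohex-2-en-1-olate | [Li+].CC(C)[C@@H]1CC[C@]([O-])(CCl)C(I)=C1 | intermediate
13 | {[(1S,4S)-1-(chloromethyl)-2-iodo-4-(propan-2-yl)cyclohex-2-en-1-yl]oxy}(triethyl)silane (O trans, CH2Cl cis to isopropyl) | CC(C)[C@@H]1CC[C@](O[Si](CC)(CC)CC)(CCl)C(I)=C1 | intermediate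
14 | 2-(trimethylsilyl)ethyl (3S,6R)-6-(chloromethyl)-3-(propan-2-yl)-6-[(triethylsilyl)oxy]cyclohex-1-ene-1-carboxylate | CC(C)[C@@H]1CC[C@](O[Si](CC)(CC)CC)(CCl)C(C(=O)OCC[Si](C)(C)C)=C1 | intermediate
15 | {[(2S,3S,6R)-6-(chloromethyl)-2-ethenyl-3-(propan-2-yl)-6-[(triethylsilyl)oxy]cyclohexylidene][2-(trimethylsilyl)ethoxy]methoxy}trimethylsilane | CC(C)[C@@H]1CC[C@](O[Si](CC)(CC)CC)(CCl)C(=C(O[Si](C)(C)C)OCC[Si](C)(C)C)[C@H]1C=C | intermediate
16 | 2-(trimethylsilyl)ethyl (1S,2S,3S,6R)-6-(chloromethyl)-2-ethenyl-3-(propan-2-yl)-6-[(triethylsilyl)oxy]cyclohexane-1-carboxylate (vinyl trans to isopropyl, ester cis to vinyl and to silyloxy) | CC(C)[C@@H]1CC[C@](O[Si](CC)(CC)CC)(CCl)[C@@H](C(=O)OCC[Si](C)(C)C)[C@H]1C=C | intermediate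
17 | tert-butyl 2-(bromomethyl)prop-2-enoate | C=C(CBr)C(=O)OC(C)(C)C | starting material
18 | tetrabutylammonium (3R,4S,5S,6S)-5-ethenyl-6-(propan-2-yl)-1-oxaspiro[2.5]octane-4-carboxylate | CC(C)[C@@H]1CC[C@]2(CO2)[C@@H](C(=O)[O-])[C@H]1C=C.CCCC[N+](CCCC)(CCCC)CCCC | intermediate
19 | 2-(tert-butoxycarbonyl)prop-2-en-1-yl (3R,4S,5S,6S)-5-ethenyl-6-(propan-2-yl)-1-oxaspiro[2.5]octane-4-carboxylate | CC(C)[C@@H]1CC[C@]2(CO2)[C@@H](C(=O)OCC(=C)C(=O)OC(C)(C)C)[C@H]1C=C | intermediate
20 | tert-butyl (5aR,6S,9R,9aS)-1-oxo-6-(propan-2-yl)-3,5a,6,7,8,9a-hexahydro-1H-spiro[2-benzoxepine-9,2'-oxirane]-4-carboxylate (cis-fused lactone, epoxide O cis to the lactone carbonyl carbon) | CC(C)[C@@H]1CC[C@]2(CO2)[C@H]3C(=O)OCC(C(=O)OC(C)(C)C)=C[C@@H]13 | intermediate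
21 | tert-butyl (5aR,6S,9R,9aS)-9-hydroxy-9-[({(2E)-2-(hydroxymethyl)-3-[(1R,6S)-3-(hydroxymethyl)-6-(propan-2-yl)cyclohex-2-en-1-yl]prop-2-enoyl}oxy)methyl]-1-oxo-6-(propan-2-yl)-1,3,5a,6,7,8,9,9a-octahydro-2-benzoxepine-4-carboxylate | CC(C)[C@@H]1CC[C@](O)(COC(=O)/C(=C/[C@H]2C=C(CO)CC[C@H]2C(C)C)CO)[C@H]2C(=O)OCC(C(=O)OC(C)(C)C)=C[C@@H]12 | intermediate
22 | (5aR,6S,9R,9aS)-9-hydroxy-9-[({(2E)-2-(hydroxymethyl)-3-[(1R,6S)-3-(hydroxymethyl)-6-(propan-2-yl)cyclohex-2-en-1-yl]prop-2-enoyl}oxy)methyl]-1-oxo-6-(propan-2-yl)-1,3,5a,6,7,8,9,9a-octahydro-2-benzoxepine-4-carboxylic acid | CC(C)[C@@H]1CC[C@](O)(COC(=O)/C(=C/[C@H]2C=C(CO)CC[C@H]2C(C)C)CO)[C@H]2C(=O)OCC(C(=O)O)=C[C@@H]12 | target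

**Step count and risk**

Total step count: 12. Longest linear sequence: 9 steps (1, 5, 6, 7, 8, 9, 10, 11, 12).

The three steps most likely to fail:

Step 3 (the proposed new method). The copper must enter on the face cis to the neighbouring isopropyl group, and uncatalysed SN2 attack of the alane at the epoxide CH2 could compete. The fallback uses known chemistry; it sets out from 5 and comes back to the route at 8. Vinyl epoxide 5 is coupled under palladium catalysis (PdCl2(MeCN)2, DMF–H2O, 25 °C, a Stille coupling of a vinyl epoxide) with tributyl[3-(tert-butyldimethylsilyloxy)prop-1-yn-1-yl]stannane. Oxidative addition with inversion puts palladium anti to the oxygen, and transmetalation and reductive elimination at the less hindered allyl terminus give tert-butyl({3-[(1R,6S)-3-(hydroxymethyl)-6-(propan-2-yl)cyclohex-2-en-1-yl]prop-2-yn-1-yl}oxy)dimethylsilane F1 with the same cis relationship. Bu4NF in THF then removes the silyl group and gives 8.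

Step 8. The enoate is trisubstituted and flanked by a quaternary carbon and the isopropyl‑bearing carbon, so addition may be slow, and the face of protonation is argued, not proven. The fallback sets out from 13 and comes back at 19, moving the conjugate addition to a far more reactive enal. Reductive carbonylation of 13 (Pd(PPh3)4, CO, Bu3SnH) gives (3S,6R)-6-(chloromethyl)-3-(propan-2-yl)-6-[(triethylsilyl)oxy]cyclohex-1-ene-1-carbaldehyde F2. Treatment with (CH2=CH)2CuLi and Me3SiCl, then mild acid, gives (1S,2S,3S,6R)-6-(chloromethyl)-2-ethenyl-3-(propan-2-yl)-6-[(triethylsilyl)oxy]cyclohexane-1-carbaldehyde F3. Pinnick oxidation (NaClO2, NaH2PO4, 2-methylbut-2-ene) gives (1S,2S,3S,6R)-6-(chloromethyl)-2-ethenyl-3-(propan-2-yl)-6-[(triethylsilyl)oxy]cyclohexane-1-carboxylic acid F4. Bu4NF (silyl ether cleavage and epoxide closure) followed by alkylation of the carboxylate with 17 gives 19.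

Step 10. Ring‑closing metathesis must form a trisubstituted, electron‑poor alkene in a seven‑membered ring next to a spiro‑epoxide. The fallback sets out from 16 and comes back at 20, closing the lactone by C–O instead of C=C bond formation. Ozonolysis of 16 (O3, then Me2S) gives 2-(trimethylsilyl)ethyl (1S,2S,3S,6R)-6-(chloromethyl)-2-formyl-3-(propan-2-yl)-6-[(triethylsilyl)oxy]cyclohexane-1-carboxylate F5. Morita–Baylis–Hillman reaction with tert-butyl acrylate (DABCO) gives 2-(trimethylsilyl)ethyl (1S,2S,3S,6R)-2-[2-(tert-butoxycarbonyl)-1-hydroxyprop-2-en-1-yl]-6-(chloromethyl)-3-(propan-2-yl)-6-[(triethylsilyl)oxy]cyclohexane-1-carboxylate F6 as a mixture of carbinol epimers, which does not matter. Bu4NF gives (3R,4S,5S,6S)-5-[2-(tert-butoxycarbonyl)-1-hydroxyprop-2-en-1-yl]-6-(propan-2-yl)-1-oxaspiro[2.5]octane-4-carboxylic acid F7. An intramolecular Mitsunobu reaction (PPh3, DIAD), which with Baylis–Hillman alcohols runs in the SN2′ sense, then lets the carboxylate attack the CH2 terminus and gives 20.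

**Further compounds**

F1 | step 3 | tert-butyl({3-[(1R,6S)-3-(hydroxymethyl)-6-(propan-2-yl)cyclohex-2-en-1-yl]prop-2-yn-1-yl}oxy)dimethylsilane | CC(C)(C)[Si](C)(C)OCC#C[C@H]1C=C(CO)CC[C@H]1C(C)C
F2 | step 8 | (3S,6R)-6-(chloromethyl)-3-(propan-2-yl)-6-[(triethylsilyl)oxy]cyclohex-1-ene-1-carbaldehyde | CC(C)[C@@H]1CC[C@](O[Si](CC)(CC)CC)(CCl)C(C=O)=C1
F3 | step 8 | (1S,2S,3S,6R)-6-(chloromethyl)-2-ethenyl-3-(propan-2-yl)-6-[(triethylsilyl)oxy]cyclohexane-1-carbaldehyde | CC(C)[C@@H]1CC[C@](O[Si](CC)(CC)CC)(CCl)[C@@H](C=O)[C@H]1C=C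
F4 | step 8 | (1S,2S,3S,6R)-6-(chloromethyl)-2-ethenyl-3-(propan-2-yl)-6-[(triethylsilyl)oxy]cyclohexane-1-carboxylic acid | CC(C)[C@@H]1CC[C@](O[Si](CC)(CC)CC)(CCl)[C@@H](C(=O)O)[C@H]1C=C
F5 | step 10 | 2-(trimethylsilyl)ethyl (1S,2S,3S,6R)-6-(chloromethyl)-2-formyl-3-(propan-2-yl)-6-[(triethylsilyl)oxy]cyclohexane-1-carboxylate | CC(C)[C@@H]1CC[C@](O[Si](CC)(CC)CC)(CCl)[C@@H](C(=O)OCC[Si](C)(C)C)[C@H]1C=O
F6 | step 10 | 2-(trimethylsilyl)ethyl (1S,2S,3S,6R)-2-[2-(tert-butoxycarbonyl)-1-hydroxyprop-2-en-1-yl]-6-(chloromethyl)-3-(propan-2-yl)-6-[(triethylsilyl)oxy]cyclohexane-1-carboxylate | CC(C)[C@@H]1CC[C@](O[Si](CC)(CC)CC)(CCl)[C@@H](C(=O)OCC[Si](C)(C)C)[C@H]1C(O)C(=C)C(=O)OC(C)(C)C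
F7 | step 10 | (3R,4S,5S,6S)-5-[2-(tert-butoxycarbonyl)-1-hydroxyprop-2-en-1-yl]-6-(propan-2-yl)-1-oxaspiro[2.5]octane-4-carboxylic acid | CC(C)[C@@H]1CC[C@]2(CO2)[C@@H](C(=O)O)[C@H]1C(O)C(=C)C(=O)OC(C)(C)C
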